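Both dihydrofuran rings are cut at their benzylic ether bonds, O1–C2 (ring A unit) and O1'–C2' (ring B unit). The key step exploits that C2 and C2' each sit para to an oxygen across their aryl ring. Both C–O bonds therefore ionise reversibly, so one acid treatment closes the two rings onto phenolic oxygens of rings A and B and lets each 2-aryl group settle trans to the aryl on C3 or C3'. The precursor is an open-chain bis(1,2,2-triarylethanol) with free resorcinol rings A and B, in which only C3 (R) and C3' (S) are fixed. It comes from ketone α-arylations and two enantiomeric dynamic kinetic resolutions.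

Key step: step 9

Numbering: benzofuran locants (O1, C2, C3, C3a, C4–C7, C7a) for the unit built on ring A (the ring carrying the styryl group), primed locants for the unit built on ring B; the same locants are used for the open-chain compounds.

Remark: the target has seven phenolic hydroxyls, so a fully O-alkylated cyclisation product would be a hepta-ether and its cleavage would remove seven groups. In this route O4 and O4' leave the key step already free, and five benzyl ethers remain.

Remark on the precursor: rings A and B are used as symmetric resorcinols, so the two hydroxyls flanking C3 (or C3') are equivalent and no oxygen has to be differentiated. The five spectator phenols are benzyl ethers, so the end game needs only BCl3 at −78 °C next to the stilbene and the two ionisable C2–O bonds.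

Assumption: in steps 5 and 8 the catalyst fixes the carbinol carbon in the sense established for aryl ketones, and the labile α-carbon follows in the Felkin–Anh sense with the ortho,ortho'-dioxygenated ring as the large group. Should the relative sense be the opposite, the enantiomeric catalyst is used in that step, because the carbinol configurations are erased in step 9.

Assumption: compounds 1, 5, 7 and 10 are catalogue chemicals.

Step 1
Reactants: 1 5-chlororesorcinol
Product: 2 1-chloro-3,5-bis(methoxymethoxy)benzene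
Conditions: NaH, MOMCl, DMF, 0 °C → rt
Reagents that add atoms: chloromethyl methyl ether (MOMCl), COCCl
Why: Williamson-type O-alkylation of the bis(phenoxide) by the α-chloro ether should give the bis(acetal), a small base-stable group that also directs the next metalation.

Step 2
Reactants: 2 1-chloro-3,5-bis(methoxymethoxy)benzene
Product: 4 2-bromo-5-chloro-1,3-bis(methoxymethoxy)benzene, via aryllithium 3 (not isolated)
Conditions: n-BuLi, THF, −78 → −20 °C; BrCCl2CCl2Br, −78 °C → rt
Reagents that add atoms: 1,2-dibromo-1,1,2,2-tetrachloroethane, BrC(Cl)(Cl)C(Cl)(Cl)Br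
Why: Directed ortho-metalation places lithium on the carbon between the two cooperating OMOM groups (meta to chlorine, so no aryne can form), and the aryllithium takes bromine from the perhaloethane.

Step 3
Reactants: 4 2-bromo-5-chloro-1,3-bis(methoxymethoxy)benzene; 5 4'-(benzyloxy)acetophenone
Product: 6 1-[4-(benzyloxy)phenyl]-2-[4-chloro-2,6-bis(methoxymethoxy)phenyl]ethan-1-one
Conditions: Pd2(dba)3 (1 mol %), P(t-Bu)3·HBF4 (4 mol %), NaOt-Bu (2.2 equiv), toluene, 50 °C
Reagents that add atoms: none
Why: Palladium-catalysed ketone α-arylation (Buchwald–Hartwig type) should occur at C–Br, which undergoes oxidative addition far faster than C–Cl at this temperature, and the hindered product enolate cannot be arylated a second time by 4.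

Step 4
Reactants: 6 1-[4-(benzyloxy)phenyl]-2-[4-chloro-2,6-bis(methoxymethoxy)phenyl]ethan-1-one; 7 1-bromo-3,5-bis(benzyloxy)benzene
Product: 8 racemic 1-[4-(benzyloxy)phenyl]-2-[3,5-bis(benzyloxy)phenyl]-2-[4-chloro-2,6-bis(methoxymethoxy)phenyl]ethan-1-one
Conditions: Pd(OAc)2 (3 mol %), P(t-Bu)3·HBF4 (6 mol %), NaOt-Bu (2.2 equiv), THF, 45 °C
Reagents that add atoms: none
Why: A second ketone α-arylation joins the stabilised enolate of 6 to the unhindered aryl bromide while the C–Cl bond is spared, and the new α-centre is left racemic on purpose because the next step epimerises it.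

Step 5
Reactants: 8 racemic triaryl ketone
Product: 9 (1S,2S)-1-[4-(benzyloxy)phenyl]-2-[3,5-bis(benzyloxy)phenyl]-2-[4-chloro-2,6-bis(methoxymethoxy)phenyl]ethan-1-ol (C1 is the later C2' and C2 the later C3')
Conditions: H2 (10 atm), RuCl2[(R)-xylBINAP][(R)-DAIPEN] (1 mol %), KOt-Bu (0.2 equiv), i-PrOH–THF, 25 °C
Reagents that add atoms: none
Why: Noyori hydrogenation under dynamic kinetic resolution should set C3' as (S), because KOt-Bu interconverts the enantiomers of 8 through the enolate faster than either is reduced, the (R,R) catalyst forms the (S)-carbinol, and the Felkin–Anh pairing (2,6-dioxygenated ring as large group) selects the matching α-epimer.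

Step 6
Reactants: 6 1-[4-(benzyloxy)phenyl]-2-[4-chloro-2,6-bis(methoxymethoxy)phenyl]ethan-1-one; 10 4-(benzyloxy)styrene
Product: 11 (E)-1-[4-(benzyloxy)phenyl]-2-{4-[2-(4-(benzyloxy)phenyl)ethenyl]-2,6-bis(methoxymethoxy)phenyl}ethan-1-one
Conditions: Pd2(dba)3 (1.5 mol %), P(t-Bu)3·HBF4 (6 mol %), Cy2NMe, 1,4-dioxane, 110 °C
Reagents that add atoms: none
Why: Mizoroki–Heck coupling of the aryl chloride under a bulky trialkylphosphine should give the E-stilbene by syn insertion and syn β-hydride elimination, and the amine base is too weak to form the ketone enolate.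

Step 7
Reactants: 11 stilbene ketone; 9 (1S,2S) chloro alcohol
Product: 12 1-[4-(benzyloxy)phenyl]-2-{4-[(E)-2-(4-(benzyloxy)phenyl)ethenyl]-2,6-bis(methoxymethoxy)phenyl}-2-{4-[(1S,2S)-2-[4-(benzyloxy)phenyl]-1-[3,5-bis(benzyloxy)phenyl]-2-hydroxyethyl]-3,5-bis(methoxymethoxy)phenyl}ethan-1-one (both epimers at C3)
Conditions: Pd(OAc)2 (5 mol %), 2-dicyclohexylphosphino-2',4',6'-triisopropylbiphenyl (10 mol %), K3PO4, toluene, 100 °C
Reagents that add atoms: none
Why: Ketone α-arylation with an aryl chloride under a bulky biarylphosphine should form the C3–ring B bond, since K3PO4 deprotonates the ketone but not the secondary alcohol, C3' has no acidic hydrogen, and C3 is deliberately left as an epimer mixture.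

Step 8
Reactants: 12 ketone (epimers at C3)
Product: 13 (1R,2R)-1-[4-(benzyloxy)phenyl]-2-{4-[(E)-2-(4-(benzyloxy)phenyl)ethenyl]-2,6-bis(methoxymethoxy)phenyl}-2-{4-[(1S,2S)-2-[4-(benzyloxy)phenyl]-1-[3,5-bis(benzyloxy)phenyl]-2-hydroxyethyl]-3,5-bis(methoxymethoxy)phenyl}ethan-1-ol
Conditions: H2 (10 atm), RuCl2[(S)-xylBINAP][(S)-DAIPEN] (2 mol %), KOt-Bu (0.2 equiv), i-PrOH–THF, 25 °C
Reagents that add atoms: none
Why: A second Noyori dynamic kinetic resolution with the enantiomeric catalyst should set C3 as (R) through fast epimerisation, (R)-selective carbonyl reduction and the same Felkin–Anh pairing, while this carbonyl-selective catalyst leaves the stilbene, the benzyl ethers and C2'/C3' alone.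

Step 9
Reactants: 13 tetrakis(methoxymethyl) diol
Product: 15 (2R,3R)-2-[4-(benzyloxy)phenyl]-6-[(E)-2-(4-(benzyloxy)phenyl)ethenyl]-3-{(2S,3S)-2-[4-(benzyloxy)phenyl]-3-[3,5-bis(benzyloxy)phenyl]-4-hydroxy-2,3-dihydro-1-benzofuran-6-yl}-2,3-dihydro-1-benzofuran-4-ol, via tetraphenol diol 14 (not isolated)
Conditions: HCl (3 M in MeOH), THF, 0.01 M, 45 °C; then CF3CO2H, CH2Cl2, 0 °C → rt
Reagents that add atoms: none
Why: HCl in methanol passes the four methoxymethyl groups to the solvent and frees the resorcinol hydroxyls of rings A and B (14); acid then ionises both secondary carbinols to cations delocalised onto the para benzyloxy oxygen, and a neighbouring hydroxyl of ring A or ring B captures each one, forming O1–C2 and O1'–C2'. The closest known reaction is the acid-promoted cyclodehydration of 2-(2-hydroxyaryl)-1-(4-alkoxyphenyl)ethanols to trans-2-aryl-2,3-dihydrobenzofurans. Each of the two rings closes in the 5-exo-trig mode, oxygen adding to the cationic carbon whose π-system lies outside the new ring. C2 and C2' are set under thermodynamic control: in CF3CO2H the C–O bonds re-ionise until each 2-aryl group lies trans to the aryl group on C3 or C3', so the carbinol configurations of 13 do not matter. The step needs O-capture over C-capture and retention at C3 and C3'. Ring carbons of the neighbouring arenes could only close four-membered rings, the two hydroxyls of each resorcinol ring are equivalent by local twofold symmetry, and C3 and C3', although attached to electron-rich rings, carry neither a leaving group nor an acidic hydrogen.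

Step 10
Reactants: 15 pentabenzyl ether
Product: 16 (2R,3R)-2-(4-hydroxyphenyl)-6-[(E)-2-(4-hydroxyphenyl)ethenyl]-3-[(2S,3S)-3-(3,5-dihydroxyphenyl)-4-hydroxy-2-(4-hydroxyphenyl)-2,3-dihydro-1-benzofuran-6-yl]-2,3-dihydro-1-benzofuran-4-ol (CNP0248228.3)
Conditions: BCl3, C6HMe5, CH2Cl2, −78 °C; then H2O
Reagents that add atoms: none
Why: Lewis-acid debenzylation with BCl3 and pentamethylbenzene as a non-basic benzyl-cation scavenger should cleave the five aryl benzyl ethers at −78 °C without touching the stilbene, and a C2–O bond that opened could only re-close to the same trans isomer.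

Compound list
1 | 5-chlororesorcinol | Oc1cc(O)cc(Cl)c1 | starting material
2 | 1-chloro-3,5-bis(methoxymethoxy)benzene | COCOc1cc(Cl)cc(OCOC)c1 | intermediate
3 | [4-chloro-2,6-bis(methoxymethoxy)phenyl]lithium | [Li]c1c(OCOC)cc(Cl)cc1OCOC | intermediate (not isolated)
4 | 2-bromo-5-chloro-1,3-bis(methoxymethoxy)benzene | COCOc1cc(Cl)cc(OCOC)c1Br | intermediate
5 | 4'-(benzyloxy)acetophenone | CC(=O)c1ccc(OCc2ccccc2)cc1 | starting material
6 | 1-[4-(benzyloxy)phenyl]-2-[4-chloro-2,6-bis(methoxymethoxy)phenyl]ethan-1-one | O=C(Cc1c(OCOC)cc(Cl)cc1OCOC)c1ccc(OCc2ccccc2)cc1 | intermediate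
7 | 1-bromo-3,5-bis(benzyloxy)benzene | Brc1cc(OCc2ccccc2)cc(OCc2ccccc2)c1 | starting material
8 | racemic 1-[4-(benzyloxy)phenyl]-2-[3,5-bis(benzyloxy)phenyl]-2-[4-chloro-2,6-bis(methoxymethoxy)phenyl]ethan-1-one | O=C(c1ccc(OCc2ccccc2)cc1)C(c1cc(OCc2ccccc2)cc(OCc2ccccc2)c1)c1c(OCOC)cc(Cl)cc1OCOC | intermediate
9 | (1S,2S)-1-[4-(benzyloxy)phenyl]-2-[3,5-bis(benzyloxy)phenyl]-2-[4-chloro-2,6-bis(methoxymethoxy)phenyl]ethan-1-ol | Clc1cc(OCOC)c([C@@H]([C@H](O)c2ccc(OCc3ccccc3)cc2)c2cc(OCc3ccccc3)cc(OCc3ccccc3)c2)c(OCOC)c1 | intermediate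
10 | 4-(benzyloxy)styrene | C=Cc1ccc(OCc2ccccc2)cc1 | starting material
11 | (E)-1-[4-(benzyloxy)phenyl]-2-{4-[2-(4-(benzyloxy)phenyl)ethenyl]-2,6-bis(methoxymethoxy)phenyl}ethan-1-one | O=C(Cc1c(OCOC)cc(/C=C/c2ccc(OCc3ccccc3)cc2)cc1OCOC)c1ccc(OCc2ccccc2)cc1 | intermediate
12 | triaryl ketone with the (1S,2S) unit on ring B, both epimers at C3 | C(c1ccccc1)Oc1ccc(/C=C/c2cc(OCOC)c(C(C(=O)c3ccc(OCc4ccccc4)cc3)c3cc(OCOC)c([C@@H]([C@H](O)c4ccc(OCc5ccccc5)cc4)c4cc(OCc5ccccc5)cc(OCc5ccccc5)c4)c(OCOC)c3)c(OCOC)c2)cc1 | intermediate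
13 | tetrakis(methoxymethyl) pentabenzyl diol, C2 (R), C3 (R), C2' (S), C3' (S) | C(c1ccccc1)Oc1ccc(/C=C/c2cc(OCOC)c([C@H]([C@@H](O)c3ccc(OCc4ccccc4)cc3)c3cc(OCOC)c([C@@H]([C@H](O)c4ccc(OCc5ccccc5)cc4)c4cc(OCc5ccccc5)cc(OCc5ccccc5)c4)c(OCOC)c3)c(OCOC)c2)cc1 | intermediate
14 | open-chain tetraphenol diol (pentabenzyl), same four configurations as 13 | C(c1ccccc1)Oc1ccc(/C=C/c2cc(O)c([C@H]([C@@H](O)c3ccc(OCc4ccccc4)cc3)c3cc(O)c([C@@H]([C@H](O)c4ccc(OCc5ccccc5)cc4)c4cc(OCc5ccccc5)cc(OCc5ccccc5)c4)c(O)c3)c(O)c2)cc1 | intermediate (not isolated)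
15 | (2R,3R,2'S,3'S) bis(trans-dihydrobenzofuran) pentabenzyl ether with free O4–H and O4'–H | C(c1ccccc1)Oc1ccc(/C=C/c2cc(O)c3c(c2)O[C@@H](c2ccc(OCc4ccccc4)cc2)[C@@H]3c2cc(O)c3c(c2)O[C@H](c2ccc(OCc4ccccc4)cc2)[C@H]3c2cc(OCc3ccccc3)cc(OCc3ccccc3)c2)cc1 | intermediate
16 | CNP0248228.3, (2R,3R,2'S,3'S) | Oc1ccc(/C=C/c2cc(O)c3c(c2)O[C@@H](c2ccc(O)cc2)[C@@H]3c2cc(O)c3c(c2)O[C@H](c2ccc(O)cc2)[C@H]3c2cc(O)cc(O)c2)cc1 | target

Total step count: 10. Longest linear sequence: 9 steps (steps 1, 2, 3, 4, 5, 7, 8, 9, 10 from compound 1).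

Steps most likely to fail

Step 9. The cations, or the electrophile released from the methoxymethyl groups, may be intercepted by ring carbons of a second molecule instead of the neighbouring hydroxyl, or closure may stall before both C2 and C2' have reached the trans arrangement. The fallback closes the rings one at a time; it sets out from 9 and returns at 15. Treating 9 with HCl/MeOH and then CF3CO2H should give the ring-B-closed chlorophenol (2S,3S)-2-[4-(benzyloxy)phenyl]-3-[3,5-bis(benzyloxy)phenyl]-6-chloro-2,3-dihydro-1-benzofuran-4-ol F1. NaH/MOMCl re-protects O4' to give its methoxymethyl ether F2. α-Arylation of 11 with F2 (Pd(OAc)2, the same biarylphosphine, NaOt-Bu, toluene, 100 °C) gives the dihydrobenzofuranyl ketone F3 as C3 epimers. Hydrogenation with RuCl2[(S)-xylBINAP][(S)-DAIPEN] and KOt-Bu gives the (1R,2R) dihydrobenzofuranyl alcohol F4. The same two-stage acid treatment removes its three methoxymethyl groups and closes ring A, returning to the route at 15.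

Step 5. The catalyst may discriminate poorly between the two α-aryl groups, or epimerisation of the hindered α-carbon may be slower than reduction, so that stereoisomers accumulate; step 8 relies on the same behaviour. The fallback separates substrate control from resolution; it sets out from 8 and returns at 9. NaBH4 in THF–MeOH should give the racemic Felkin alcohol F5. Esterification with (S)-O-acetylmandelic acid (EDC·HCl, DMAP, CH2Cl2, 0 °C) gives the (S)-O-acetylmandelate of 9 F6 and the (S)-O-acetylmandelate of the enantiomeric alcohol F7, which are separated by chromatography or crystallisation; F7 is set aside. K2CO3 in MeOH releases 9 from F6, and the route resumes at 9.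

Step 7. Arylpalladium chloride may oxidise the free carbinol of 9 to the ketone (which would make C3' labile again), or the hindered enolate may couple too slowly with the unactivated chloride. The fallback masks the alcohol so that a strong-base protocol can be used; it sets out from 9 and returns at 12. TBSOTf and 2,6-lutidine in CH2Cl2 at −78 °C should give the tert-butyldimethylsilyl ether of 9 F8. α-Arylation of 11 with F8 (Pd(OAc)2, P(t-Bu)3·HBF4, NaOt-Bu, toluene, 80 °C) gives the silyl ether of 12 F9. Bu4NF buffered with AcOH in THF removes the silyl group, and the route resumes at 12.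

Further compounds
F1 | step 9 | ring-B-closed chlorophenol (2S,3S)-2-[4-(benzyloxy)phenyl]-3-[3,5-bis(benzyloxy)phenyl]-6-chloro-2,3-dihydro-1-benzofuran-4-ol | Clc1cc(O)c2c(c1)O[C@H](c1ccc(OCc3ccccc3)cc1)[C@H]2c1cc(OCc2ccccc2)cc(OCc2ccccc2)c1
F2 | step 9 | methoxymethyl ether of F1, (2S,3S)-2-[4-(benzyloxy)phenyl]-3-[3,5-bis(benzyloxy)phenyl]-6-chloro-4-(methoxymethoxy)-2,3-dihydro-1-benzofuran | Clc1cc(OCOC)c2c(c1)O[C@H](c1ccc(OCc3ccccc3)cc1)[C@H]2c1cc(OCc2ccccc2)cc(OCc2ccccc2)c1
F3 | step 9 | dihydrobenzofuranyl ketone from 11 and F2, both epimers at C3 | C(c1ccccc1)Oc1ccc(/C=C/c2cc(OCOC)c(C(C(=O)c3ccc(OCc4ccccc4)cc3)c3cc(OCOC)c4c(c3)O[C@H](c3ccc(OCc5ccccc5)cc3)[C@H]4c3cc(OCc4ccccc4)cc(OCc4ccccc4)c3)c(OCOC)c2)cc1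
F4 | step 9 | (1R,2R) dihydrobenzofuranyl alcohol from F3 | C(c1ccccc1)Oc1ccc(/C=C/c2cc(OCOC)c([C@H]([C@@H](O)c3ccc(OCc4ccccc4)cc3)c3cc(OCOC)c4c(c3)O[C@H](c3ccc(OCc5ccccc5)cc3)[C@H]4c3cc(OCc4ccccc4)cc(OCc4ccccc4)c3)c(OCOC)c2)cc1
F5 | step 5 | racemic Felkin alcohol (1RS,2RS), that is 9 together with its (1R,2R) enantiomer; the SMILES shows the (1R,2R) enantiomer | Clc1cc(OCOC)c([C@H]([C@@H](O)c2ccc(OCc3ccccc3)cc2)c2cc(OCc3ccccc3)cc(OCc3ccccc3)c2)c(OCOC)c1
F6 | step 5 | (S)-O-acetylmandelate of 9 | Clc1cc(OCOC)c([C@@H]([C@H](OC(=O)[C@@H](OC(C)=O)c2ccccc2)c2ccc(OCc3ccccc3)cc2)c2cc(OCc3ccccc3)cc(OCc3ccccc3)c2)c(OCOC)c1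
F7 | step 5 | (S)-O-acetylmandelate of the enantiomeric (1R,2R) alcohol | Clc1cc(OCOC)c([C@H]([C@@H](OC(=O)[C@@H](OC(C)=O)c2ccccc2)c2ccc(OCc3ccccc3)cc2)c2cc(OCc3ccccc3)cc(OCc3ccccc3)c2)c(OCOC)c1
F8 | step 7 | tert-butyldimethylsilyl ether of 9 | Clc1cc(OCOC)c([C@@H]([C@H](O[Si](C)(C)C(C)(C)C)c2ccc(OCc3ccccc3)cc2)c2cc(OCc3ccccc3)cc(OCc3ccccc3)c2)c(OCOC)c1
F9 | step 7 | tert-butyldimethylsilyl ether of 12, both epimers at C3 | C(c1ccccc1)Oc1ccc(/C=C/c2cc(OCOC)c(C(C(=O)c3ccc(OCc4ccccc4)cc3)c3cc(OCOC)c([C@@H]([C@H](O[Si](C)(C)C(C)(C)C)c4ccc(OCc5ccccc5)cc4)c4cc(OCc5ccccc5)cc(OCc5ccccc5)c4)c(OCOC)c3)c(OCOC)c2)cc1
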